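The earlier runs and the new flask come from a simulation with made-up constants, noise included.

Two excesses are asked, and one choice between birch and larch, which share their charge and differ in time.

| setting | zeta | beta | birch | larch |
|---|---|---|---|---|
| left-handed substrate | 0.050 M | 0.075 M | 0.10 M | 0.10 M |
| right-handed substrate | 0.050 M | 0.075 M | 0.10 M | 0.10 M |
| solid reagent | 0.30 M | 0.30 M | 0.300 M | 0.300 M |
| remark | run made earlier | run made earlier |  |  |
| time |  |  | 8.0 h | 2.5 h |

- zeta (time / h: right-handed substrate / %, left-handed substrate / %): 1.00: 38, 28; 2.00: 35, 20; 3.00: 25, 16; 4.00: 18, 8; 5.00: 15, 6; 6.00: 12, 8
- beta (time / h: right-handed substrate / %, left-handed substrate / %): 1.00: 36, 31; 2.00: 33, 20; 3.00: 27, 15; 4.00: 18, 13; 5.00: 11, 9; 6.00: 12, 6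

(scatter of a reading: 2 percentage points)

* the flask that ends with the higher excess of right-handed substrate over left-handed substrate among what is left of the two, or "neither" when 2 percentage points or less lies between them (birch / larch / neither)
* excess of right-handed substrate over left-handed substrate among what is left of the two at the end, birch
* excess of right-handed substrate over left-handed substrate among what is left of the two at the end, larch

- coupling partner is single-handed; left-handed substrate and right-handed substrate are mirror images of each other, charged as a racemate, each of them at the stated concentration
- given per volume of solution although it is solid: solid reagent
- the earlier runs were read with a standard deviation of 2 percentage points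
- what may be going on: coupling partner + left-handed substrate -> left-handed product; coupling partner + right-handed substrate -> right-handed product; left-handed substrate <-> achiral form; right-handed substrate <-> achiral form; achiral form -> side product; solid reagent <-> coupling partner; left-handed product <-> right-handed product
- at the start none of the solid reagent is in solution
- an excess is the difference of the two amounts in percent of their sum
- an excess is below zero if the other one leads
- the handed part of coupling partner does not stay in what it makes, so the products of the two hands are mirror images too

Solid reagent stands the same in both flasks, 1.50 parts to one part of substrate charged, so by hand it opens no gap between them. If each substrate is lost in proportion to itself, the fraction left does not depend on the charge, and the runs agree: at the last reading zeta keeps 20.0% and beta 18.0%, so both runs can be pooled. Time remains: birch runs 8.0 h, larch 2.5 h.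

The excess of right-handed substrate starts at zero and rises while left-handed substrate is lost faster. Passage through the achiral form should pull back harder as the excess grows, so the gain per hour should shrink with the distance to a plateau. Pooled from 3.00 h to 6.00 h, the readings put that plateau at 26.0%. The pooled excess at 1.00 h is 11.3%, which gives 1.76 h for the climb time (relaxation time), the time over which the distance to the plateau falls by the factor e. This is a rough reading: the pooled excess at 2.00 h is 25.9%, above the 17.7% it implies. My reckoning gives birch 25.8% and larch 19.7%, a gap of 6 percentage points, wider than the margin, so it commits to birch.

The forecast says neither, with 26% for birch and 24.5% for larch: “Larch at 2.5 h is essentially there”. It parts from this reckoning on larch.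

Birch ends at 27.6% and larch at 21.4%, so the answer is birch. Birch's own excess stood at 19.4% after 2.00 h and 24.5% after 4.00 h, still climbing past the time at which larch stops. In climb times as read from the runs, larch stops after 1.42 and birch after 4.55, which by that estimate leaves 24.2% and 1.06% of the climb open.

    coupling partner + left-handed substrate → left-handed product (k = 19.0 M⁻¹ h⁻¹)
    coupling partner + right-handed substrate → right-handed product (k = 1.70 M⁻¹ h⁻¹)
    left-handed substrate ⇌ achiral form (K = 0.430, k = 0.990 h⁻¹)
    right-handed substrate ⇌ achiral form (K = 0.430, k = 0.990 h⁻¹)
    achiral form → side product (k = 0.0510 h⁻¹)
    solid reagent ⇌ coupling partner, rate k6*(cs6 - [coupling partner]) while solid is left; crystals form when [coupling partner] > cs6 (solubility = 39.0 mM, k = 3.20 h⁻¹)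
    left-handed product ⇌ right-handed product (k = 0.620 h⁻¹)

For birch read at 2.0 h, the climb time gives 17.7%; that flask gives 19.4%.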